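**Retrosynthetic overview**

1. Target 24 comes from bis(phenylboronate) 23, in which both diols are masked and are freed at the end by neutral transesterification.
2. Key disconnection: ring B (pyran O2–C1=C8a–C4a–C4=C3) is cut at C3=C4 into an ester carbonyl (C3) and a phosphonium ylide (C4), i.e. side-chain acid 19 plus core enol phosphonium salt 12, joined by one-pot O-acylation and intramolecular ester Wittig olefination.
3. Enabling feature: in ring A the push–pull chain O2–C1=C8a–C4a=C5–C6=O makes O2 an acylable vinylogous carboxylate oxygen and makes C4 (on C4a) the γ-carbon of the C4a=C5–C6=O enone, which stabilises an ylide; ester carbonyl and ylide carbon end up six atoms apart.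
4. Core 12 comes from phenol 9: a reagent-controlled hydroxylative dearomatization sets C7 and a boronic-acid-tethered oxa-Michael addition sets C8 cis to it; the arene comes from 4-hydroxy-3-methylbenzaldehyde by chlorination, directed ortho-metalation/hydroxymethylation and PPh3·HBr.
5. Acid 19 comes from L-isoleucine (C4', C5'), a chelation-controlled MeMgBr addition (C3') and a cross-metathesis (E-acid). Ring order: ring A (the original arene), then the two temporary dioxaborolanes, then ring B (pyran) last.

Key step: step 14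

Remark on numbering: the core uses isochromene numbering (O2, C1, C3 to C8a) and the side chain primed numbers (C1' on C3).
Assumption: in step 6 the enantiomer of the diiodyl reagent (made beforehand from commercial enantiopure 2,2'-diiodo-1,1'-binaphthyl and dimethyldioxirane) is taken to be the one that delivers oxygen to the face that gives the 7S quinol; a pilot run shows which one this is.

**Route**

Step 1
Reactants: 1 4-hydroxy-3-methylbenzaldehyde
Product: 2 3-chloro-4-hydroxy-5-methylbenzaldehyde
Conditions: NCS (1.05 equiv), AcOH, 50 °C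
Reagents that add atoms: N-chlorosuccinimide O=C1CCC(=O)N1Cl
Why: Electrophilic aromatic chlorination should go to the only free position ortho to the phenol (the future C5), the formyl group deactivating the two remaining positions.

Step 2
Reactants: 2 3-chloro-4-hydroxy-5-methylbenzaldehyde
Product: 3 3-chloro-4-(methoxymethoxy)-5-methylbenzaldehyde
Conditions: MOMCl, iPr2NEt, CH2Cl2, 0 °C to rt
Reagents that add atoms: chloromethyl methyl ether COCCl
Why: O-Alkylation of the acidic phenol (MOM protection) removes the phenolic proton before the metalation; no stereocentre is involved.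

Step 3
Reactants: 3 3-chloro-4-(methoxymethoxy)-5-methylbenzaldehyde
Product: 6 4-chloro-5-(methoxymethoxy)-6-methyl-1,3-dihydro-2-benzofuran-1-ol (lactol), via lithium α-amino alkoxide 4 (not isolated), via ortho-lithiated alkoxide 5 (not isolated)
Conditions: LiN(Me)CH2CH2NMe2 (from MeNHCH2CH2NMe2 and n-BuLi), THF, −20 °C; s-BuLi, −78 °C; CH2O (monomer in THF), −78 °C; 1 M HCl, 0 °C
Reagents that add atoms: formaldehyde C=O
Why: Directed ortho-metalation with in situ protection of the aldehyde as an α-amino alkoxide: this group and the neighbouring chlorine together direct lithiation to the position between them (the future C4a), formaldehyde hydroxymethylates the aryllithium, and on work-up the hydroxy aldehyde closes to the lactol, whose hemiacetal carbon is an epimer mixture that is lost in step 4.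

Step 4
Reactants: 6 4-chloro-5-(methoxymethoxy)-6-methyl-1,3-dihydro-2-benzofuran-1-ol
Product: 8 [(2-chloro-6-formyl-3-hydroxy-4-methylphenyl)methyl]triphenylphosphonium tetrafluoroborate, via phosphonium bromide 7 (not isolated)
Conditions: PPh3·HBr (2.2 equiv), MeCN, 80 °C; then NaBF4 (aq), CH2Cl2, rt
Reagents that add atoms: triphenylphosphine hydrobromide c1ccc(cc1)[PH+](c1ccccc1)c1ccccc1.[Br-]; sodium tetrafluoroborate [Na+].F[B-](F)(F)F
Why: Conversion of a benzylic alcohol into its phosphonium salt with PPh3·HBr (substitution through the benzylic bromide of the ring-opened lactol, as in the standard preparation of (2-hydroxybenzyl)triphenylphosphonium bromide), the same acid cleaving the MOM acetal; anion exchange removes bromide, which the pentavalent iodine oxidant of step 6 could oxidise.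

Step 5
Reactants: 8 [(2-chloro-6-formyl-3-hydroxy-4-methylphenyl)methyl]triphenylphosphonium tetrafluoroborate
Product: 9 {[2-chloro-6-(dimethoxymethyl)-3-hydroxy-4-methylphenyl]methyl}triphenylphosphonium tetrafluoroborate
Conditions: HC(OMe)3, MeOH, camphorsulfonic acid (cat.), rt; NaHCO3 (solid)
Reagents that add atoms: trimethyl orthoformate COC(OC)OC; methanol CO
Why: Acid-catalysed acetalization masks the para-formyl group, whose strong electron withdrawal would otherwise slow the oxidation of the phenol in step 6; no stereocentre is involved.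

Step 6
Reactants: 9 {[2-chloro-6-(dimethoxymethyl)-3-hydroxy-4-methylphenyl]methyl}triphenylphosphonium tetrafluoroborate
Product: 11 {[(4S)-2-chloro-6-formyl-4-hydroxy-4-methyl-3-oxocyclohexa-1,5-dien-1-yl]methyl}triphenylphosphonium tetrafluoroborate, via acetal quinol 10 (not isolated)
Conditions: 2,2'-diiodyl-1,1'-binaphthyl (1.1 equiv) as the single enantiomer that gives the 7S quinol, DME/CH2Cl2, −20 °C to rt; then TFA, H2O, THF, 0 °C; used at once in step 7
Reagents that add atoms: 2,2'-diiodyl-1,1'-binaphthyl O=I(=O)c1ccc2ccccc2c1-c1c(I(=O)=O)ccc2ccccc12; water O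
Why: Ortho-selective hydroxylative phenol dearomatization by a pentavalent iodine reagent (the phenol binds to iodine and oxygen is delivered intramolecularly to the methyl-bearing ortho carbon, which carries positive charge better than the chlorine-bearing one), the C2-symmetric binaphthyl backbone distinguishing the two ring faces so that C7 is set as S under reagent control, after which aqueous acid unmasks the aldehyde.

Step 7
Reactants: 11 {[(4S)-2-chloro-6-formyl-4-hydroxy-4-methyl-3-oxocyclohexa-1,5-dien-1-yl]methyl}triphenylphosphonium tetrafluoroborate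
Product: 12 {[(3aS,7aS,4E)-6-chloro-4-(hydroxymethylidene)-7a-methyl-7-oxo-2-phenyl-3a,4,7,7a-tetrahydro-1,3,2-benzodioxaborol-5-yl]methyl}triphenylphosphonium tetrafluoroborate (core enol, C7/C8 diol as phenylboronate)
Conditions: PhB(OH)2 (1.1 equiv), N-methylmorpholine (10 mol%), 4 Å molecular sieves, CH2Cl2, rt
Reagents that add atoms: phenylboronic acid OB(O)c1ccccc1
Why: Boronic-acid-mediated intramolecular oxa-Michael addition: the boronic acid esterifies the tertiary C7 hydroxyl and its remaining B–OH oxygen adds to C8 (β-carbon of the enal, δ-carbon of the dienone), which is only possible on the face of the C7 oxygen, so C8 is set as S, cis to C7, by the five-membered dioxaborolane, and the resulting enolate rests as the conjugated C1 enol.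

Step 8
Reactants: 13 L-isoleucine
Product: 14 (2S,3S)-2-hydroxy-3-methylpentanoic acid
Conditions: NaNO2, 1 M H2SO4, H2O, 0 °C to rt
Reagents that add atoms: water O
Why: Diazotization of an α-amino acid goes with net retention (the carboxylate displaces N2 to an α-lactone that water opens, two inversions), so the 2S,3S configuration that becomes C4' and C5' is kept.

Step 9
Reactants: 14 (2S,3S)-2-hydroxy-3-methylpentanoic acid
Product: 15 (2S,3S)-2-hydroxy-N-methoxy-N,3-dimethylpentanamide
Conditions: MeNHOMe·HCl, EDC·HCl, HOBt, N-methylmorpholine, CH2Cl2, 0 °C to rt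
Reagents that add atoms: N,O-dimethylhydroxylamine hydrochloride CNOC.Cl
Why: Carbodiimide amide coupling to the N-methoxy-N-methylamide, HOBt keeping the activated α-hydroxy acid from epimerising, so both stereocentres are carried over unchanged.

Step 10
Reactants: 15 (2S,3S)-2-hydroxy-N-methoxy-N,3-dimethylpentanamide
Product: 16 (4S,5S)-4-hydroxy-5-methylhept-1-en-3-one
Conditions: CH2=CHMgBr (3 equiv), THF, −20 to 0 °C; inverse quench into cold 1 M HCl
Reagents that add atoms: vinylmagnesium bromide C=C[Mg]Br
Why: Weinreb ketone synthesis: after deprotonation of the hydroxyl the Grignard reagent adds once because the magnesium-chelated adduct survives until the acidic quench, which also protonates the released amine and keeps it from adding to the enone, while the alkoxide form protects C4' from enolisation.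

Step 11
Reactants: 16 (4S,5S)-4-hydroxy-5-methylhept-1-en-3-one
Product: 17 (3R,4S,5S)-3,5-dimethylhept-1-ene-3,4-diol
Conditions: MeMgBr (3 equiv), THF, −78 °C; NH4Cl (aq)
Reagents that add atoms: methylmagnesium bromide C[Mg]Br
Why: Chelation-controlled 1,2-addition (cyclic chelate model): the magnesium alkoxide at C4' and the ketone oxygen form a five-membered chelate and MeMgBr attacks from the face of the C4' hydrogen, anti to the sec-butyl group, which sets C3' as R (the two hydroxyls anti along the main chain).

Step 12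
Reactants: 17 (3R,4S,5S)-3,5-dimethylhept-1-ene-3,4-diol
Product: 18 (4R,5S)-5-[(2S)-butan-2-yl]-4-ethenyl-4-methyl-2-phenyl-1,3,2-dioxaborolane
Conditions: PhB(OH)2 (1.0 equiv), MgSO4, CH2Cl2, rt
Reagents that add atoms: phenylboronic acid OB(O)c1ccccc1
Why: Condensation of the 1,2-diol with a boronic acid gives the cyclic boronate, a protecting group that is put on and taken off under neutral conditions; no stereocentre is touched.

Step 13
Reactants: 18 (4R,5S)-5-[(2S)-butan-2-yl]-4-ethenyl-4-methyl-2-phenyl-1,3,2-dioxaborolane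
Product: 19 (2E)-3-{(4R,5S)-5-[(2S)-butan-2-yl]-4-methyl-2-phenyl-1,3,2-dioxaborolan-4-yl}prop-2-enoic acid
Conditions: acrylic acid (4 equiv), second-generation Hoveyda–Grubbs catalyst RuCl2(H2IMes)(=CH-C6H4-2-OiPr) (5 mol%), CH2Cl2, 40 °C
Reagents that add atoms: acrylic acid C=CC(=O)O
Why: Olefin cross-metathesis between the vinyl group of 18 (slow to homodimerise next to a quaternary carbon) and acrylic acid, the E geometry being the thermodynamic outcome of reversible metathesis; no stereocentre is touched.

Step 14
Reactants: 19 (2E)-3-{(4R,5S)-5-[(2S)-butan-2-yl]-4-methyl-2-phenyl-1,3,2-dioxaborolan-4-yl}prop-2-enoic acid; 12 core enol phosphonium tetrafluoroborate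
Product: 23 bis(phenylboronate) of the target (C7/C8 and C3'/C4' diols each as a 2-phenyl-1,3,2-dioxaborolane), via acid chloride 20 (not isolated), via enol ester phosphonium salt 21 (not isolated), via phosphonium ylide 22 (not isolated)
Conditions: 19, Me2C=C(Cl)NMe2, ClCH2CH2Cl, 0 °C; add to 12 and Et3N (1.05 equiv), −20 °C to rt; then Et3N (2 equiv), 80 °C
Reagents that add atoms: none
Why: The chloroenamine turns 19 into acid chloride 20, which acylates the most acidic site of 12, the enol oxygen O2 of the vinylogous acid O2–C1=C8a–C4a=C5–C6=O, to give enol ester 21; further Et3N removes a proton from C4, whose ylide 22 is stabilised through C4a=C5–C6=O, and the ylide carbon adds to the ester carbonyl C3, the oxaphosphetane collapsing to the C3=C4 enol ether and Ph3P=O (intramolecular Wittig olefination of an ester). The closest known reaction is the one-pot acylation/intramolecular ester-Wittig synthesis of benzofurans from (2-hydroxybenzyl)triphenylphosphonium salts, acid chlorides and Et3N, together with the phosphine-mediated furan syntheses that run through O-acylated enolates. Ring B closes in the 6-exo-trig mode (C4 onto the exocyclic C3=O), after which the new double bond is endocyclic. No stereocentre is formed: C7 and C8 are locked in the dioxaborolane, C3', C4' and C5' are remote, and the E alkene is not touched. The step needs O2-acylation and olefination to win over O6- or C-acylation and over acyl transfer: an O6 ester cannot cyclise (it would need a bridgehead alkene) and returns by acyl transfer, the enol ester geometry equilibrates by reversible amine addition at C1, and however the adduct O2–C3(O−)–C4–P+ is reached, irreversible loss of Ph3P=O drains it to 23.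

Step 15
Reactants: 23 bis(phenylboronate) of the target
Product: 24 (7S,8S)-5-chloro-3-[(1E,3R,4S,5S)-3,4-dihydroxy-3,5-dimethylhept-1-en-1-yl]-7,8-dihydroxy-7-methyl-7,8-dihydro-6H-isochromen-6-one
Conditions: pinacol (20 equiv), MeOH/CH2Cl2, rt
Reagents that add atoms: none
Why: Boronate transesterification: pinacol forms the more stable tetrasubstituted dioxaborolane and so should free both diols under neutral conditions that spare the tertiary allylic alcohol and the vinylogous ester of ring B; no stereocentre is touched.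

**Compound list**

1 | 4-hydroxy-3-methylbenzaldehyde | Cc1cc(C=O)ccc1O | starting material
2 | 3-chloro-4-hydroxy-5-methylbenzaldehyde | Cc1cc(C=O)cc(Cl)c1O | intermediate
3 | 3-chloro-4-(methoxymethoxy)-5-methylbenzaldehyde | COCOc1c(C)cc(C=O)cc1Cl | intermediate
4 | lithium [3-chloro-4-(methoxymethoxy)-5-methylphenyl]{[2-(dimethylamino)ethyl](methyl)amino}methanolate | [Li+].[O-]C(N(C)CCN(C)C)c1cc(C)c(OCOC)c(Cl)c1 | intermediate (not isolated)
5 | the 2-lithio derivative of 4 (lithium between the alkoxide-bearing carbon and chlorine) | [Li+].[O-]C(N(C)CCN(C)C)c1cc(C)c(OCOC)c(Cl)c1[Li] | intermediate (not isolated)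
6 | 4-chloro-5-(methoxymethoxy)-6-methyl-1,3-dihydro-2-benzofuran-1-ol (hemiacetal carbon unassigned, both epimers) | OC1OCc2c(Cl)c(OCOC)c(C)cc12 | intermediate
7 | [(2-chloro-6-formyl-3-hydroxy-4-methylphenyl)methyl]triphenylphosphonium bromide | O=Cc1cc(C)c(O)c(Cl)c1C[P+](c1ccccc1)(c1ccccc1)c1ccccc1.[Br-] | intermediate (not isolated)
8 | [(2-chloro-6-formyl-3-hydroxy-4-methylphenyl)methyl]triphenylphosphonium tetrafluoroborate | O=Cc1cc(C)c(O)c(Cl)c1C[P+](c1ccccc1)(c1ccccc1)c1ccccc1.F[B-](F)(F)F | intermediate
9 | {[2-chloro-6-(dimethoxymethyl)-3-hydroxy-4-methylphenyl]methyl}triphenylphosphonium tetrafluoroborate | COC(OC)c1cc(C)c(O)c(Cl)c1C[P+](c1ccccc1)(c1ccccc1)c1ccccc1.F[B-](F)(F)F | intermediate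
10 | {[(4S)-2-chloro-6-(dimethoxymethyl)-4-hydroxy-4-methyl-3-oxocyclohexa-1,5-dien-1-yl]methyl}triphenylphosphonium tetrafluoroborate | COC(OC)C1=C[C@](C)(O)C(=O)C(Cl)=C1C[P+](c1ccccc1)(c1ccccc1)c1ccccc1.F[B-](F)(F)F | intermediate (not isolated)
11 | {[(4S)-2-chloro-6-formyl-4-hydroxy-4-methyl-3-oxocyclohexa-1,5-dien-1-yl]methyl}triphenylphosphonium tetrafluoroborate | O=CC1=C[C@](C)(O)C(=O)C(Cl)=C1C[P+](c1ccccc1)(c1ccccc1)c1ccccc1.F[B-](F)(F)F | intermediate
12 | {[(3aS,7aS,4E)-6-chloro-4-(hydroxymethylidene)-7a-methyl-7-oxo-2-phenyl-3a,4,7,7a-tetrahydro-1,3,2-benzodioxaborol-5-yl]methyl}triphenylphosphonium tetrafluoroborate | O/C=C1/[C@@H]2OB(c3ccccc3)O[C@]2(C)C(=O)C(Cl)=C1C[P+](c4ccccc4)(c4ccccc4)c4ccccc4.F[B-](F)(F)F | intermediate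
13 | L-isoleucine, (2S,3S)-2-amino-3-methylpentanoic acid | CC[C@H](C)[C@H](N)C(=O)O | starting material
14 | (2S,3S)-2-hydroxy-3-methylpentanoic acid | CC[C@H](C)[C@H](O)C(=O)O | intermediate
15 | (2S,3S)-2-hydroxy-N-methoxy-N,3-dimethylpentanamide | CC[C@H](C)[C@H](O)C(=O)N(C)OC | intermediate
16 | (4S,5S)-4-hydroxy-5-methylhept-1-en-3-one | CC[C@H](C)[C@H](O)C(=O)C=C | intermediate
17 | (3R,4S,5S)-3,5-dimethylhept-1-ene-3,4-diol | CC[C@H](C)[C@H](O)[C@](C)(O)C=C | intermediate
18 | (4R,5S)-5-[(2S)-butan-2-yl]-4-ethenyl-4-methyl-2-phenyl-1,3,2-dioxaborolane | CC[C@H](C)[C@H](O1)[C@](C)(OB1c2ccccc2)C=C | intermediate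
19 | (2E)-3-{(4R,5S)-5-[(2S)-butan-2-yl]-4-methyl-2-phenyl-1,3,2-dioxaborolan-4-yl}prop-2-enoic acid | CC[C@H](C)[C@H](O1)[C@](C)(OB1c2ccccc2)/C=C/C(=O)O | intermediate
20 | (2E)-3-{(4R,5S)-5-[(2S)-butan-2-yl]-4-methyl-2-phenyl-1,3,2-dioxaborolan-4-yl}prop-2-enoyl chloride | CC[C@H](C)[C@H](O1)[C@](C)(OB1c2ccccc2)/C=C/C(=O)Cl | intermediate (not isolated)
21 | enol ester of 12 (at O2, E) with the acyl group of 19, as phosphonium tetrafluoroborate | CC[C@H](C)[C@H](O5)[C@](C)(OB5c6ccccc6)/C=C/C(=O)O/C=C1/[C@@H]2OB(c3ccccc3)O[C@]2(C)C(=O)C(Cl)=C1C[P+](c4ccccc4)(c4ccccc4)c4ccccc4.F[B-](F)(F)F | intermediate (not isolated)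
22 | triphenylphosphonium ylide of 21 (ylide carbon C4) | CC[C@H](C)[C@H](O5)[C@](C)(OB5c6ccccc6)/C=C/C(=O)O/C=C1/[C@@H]2OB(c3ccccc3)O[C@]2(C)C(=O)C(Cl)=C1C=P(c4ccccc4)(c4ccccc4)c4ccccc4 | intermediate (not isolated)
23 | (7S,8S)-5-chloro-7-methyl-7,8-(phenylboranediyldioxy)-3-[(E)-2-{(4R,5S)-5-[(2S)-butan-2-yl]-4-methyl-2-phenyl-1,3,2-dioxaborolan-4-yl}ethenyl]-7,8-dihydro-6H-isochromen-6-one | CC[C@H](C)[C@H](O5)[C@](C)(OB5c6ccccc6)/C=C/C1=CC2=C(Cl)C(=O)[C@@]3(C)OB(c4ccccc4)O[C@H]3C2=CO1 | intermediate
24 | (7S,8S)-5-chloro-3-[(1E,3R,4S,5S)-3,4-dihydroxy-3,5-dimethylhept-1-en-1-yl]-7,8-dihydroxy-7-methyl-7,8-dihydro-6H-isochromen-6-one | CC[C@H](C)[C@H](O)[C@](C)(O)/C=C/C1=CC2=C(Cl)C(=O)[C@@](C)(O)[C@@H](O)C2=CO1 | target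

**Step count and risks**

Total step count: 15. Longest linear sequence: 9 steps (steps 1 to 7, 14 and 15).

Steps most likely to fail:

Step 6. Oxygen transfer to a phenol that still carries two electron-withdrawing groups (chlorine and the phosphoniomethyl group) may be slow, and the facial selectivity of the chiral reagent on this hexasubstituted arene may be poor. Fallback (resolution instead of reagent control): 9 is dearomatized with achiral stabilised 2-iodoxybenzoic acid (THF, rt) to the racemic acetal quinol, i.e. 10 together with its enantiomer, the (4R)-acetal quinol F1. Aqueous TFA gives the racemic enal, 11 together with the (4R)-enal F2, and the conditions of step 7 give the racemic boronate, 12 together with the (3aR,7aR)-boronate F3. This salt is resolved by preparative chromatography on a chiral stationary phase, F3 is discarded, and 12 re-enters the route at step 14.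

Step 14. The tetrahedral adduct may collapse by loss of the enolate oxygen (O-to-C acyl transfer), or the ylide may be acylated at carbon, so that a stabilised acyl ylide builds up instead of losing Ph3P=O. Fallback (acyl shift and cyclodehydration without phosphorus): from 12, aqueous Na2CO3 in THF hydrolyses the vinylogously stabilised phosphonium salt to the C4-methyl enol F4, (3aS,7aS,4E)-6-chloro-4-(hydroxymethylidene)-5,7a-dimethyl-2-phenyl-3a,4-dihydro-1,3,2-benzodioxaborol-7(7aH)-one. Acylation of F4 with 20 (from 19 as in step 14) and Et3N gives the enol ester F5. LiN(SiMe3)2 in THF at −78 °C deprotonates the C4 methyl group and triggers a vinylogous Baker–Venkataraman acyl shift to the 1,5-dicarbonyl compound F6 (C3 ketone, C1 enol). Acetic acid then cyclodehydrates F6 to 23, where the route continues.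

Step 3. The ortho-lithiated chloroarene may lose LiCl to an aryne before it is trapped, or metalation may occur at the other ortho position. Fallback (preformed acetal and a magnesium amide base): 3 is converted with HC(OMe)3, MeOH and pyridinium p-toluenesulfonate into the dimethyl acetal F7, 1-chloro-5-(dimethoxymethyl)-2-(methoxymethoxy)-3-methylbenzene. TMPMgCl·LiCl (THF, 0 °C) magnesiates between the acetal and the chlorine to give the arylmagnesium chloride F8, which should not eliminate at this temperature. Monomeric formaldehyde gives the benzylic alcohol F9, and AcOH/H2O/THF hydrolyses the acetal, the hydroxy aldehyde closing to lactol 6, where the route continues.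

Further compounds

F1 | step 6 | {[(4R)-2-chloro-6-(dimethoxymethyl)-4-hydroxy-4-methyl-3-oxocyclohexa-1,5-dien-1-yl]methyl}triphenylphosphonium tetrafluoroborate | COC(OC)C1=C[C@@](C)(O)C(=O)C(Cl)=C1C[P+](c1ccccc1)(c1ccccc1)c1ccccc1.F[B-](F)(F)F
F2 | step 6 | {[(4R)-2-chloro-6-formyl-4-hydroxy-4-methyl-3-oxocyclohexa-1,5-dien-1-yl]methyl}triphenylphosphonium tetrafluoroborate | O=CC1=C[C@@](C)(O)C(=O)C(Cl)=C1C[P+](c1ccccc1)(c1ccccc1)c1ccccc1.F[B-](F)(F)F
F3 | step 6 | {[(3aR,7aR,4E)-6-chloro-4-(hydroxymethylidene)-7a-methyl-7-oxo-2-phenyl-3a,4,7,7a-tetrahydro-1,3,2-benzodioxaborol-5-yl]methyl}triphenylphosphonium tetrafluoroborate | O/C=C1/[C@H]2OB(c3ccccc3)O[C@@]2(C)C(=O)C(Cl)=C1C[P+](c4ccccc4)(c4ccccc4)c4ccccc4.F[B-](F)(F)F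
F4 | step 14 | (3aS,7aS,4E)-6-chloro-4-(hydroxymethylidene)-5,7a-dimethyl-2-phenyl-3a,4-dihydro-1,3,2-benzodioxaborol-7(7aH)-one | O/C=C1/[C@@H]2OB(c3ccccc3)O[C@]2(C)C(=O)C(Cl)=C1C
F5 | step 14 | enol ester of F4 (at O2, E) with the acyl group of 19 | CC[C@H](C)[C@H](O5)[C@](C)(OB5c6ccccc6)/C=C/C(=O)O/C=C1/[C@@H]2OB(c3ccccc3)O[C@]2(C)C(=O)C(Cl)=C1C
F6 | step 14 | (3aS,7aS)-6-chloro-4-(hydroxymethylidene)-7a-methyl-2-phenyl-5-[(3E)-2-oxo-4-{(4R,5S)-5-[(2S)-butan-2-yl]-4-methyl-2-phenyl-1,3,2-dioxaborolan-4-yl}but-3-en-1-yl]-3a,4-dihydro-1,3,2-benzodioxaborol-7(7aH)-one | CC[C@H](C)[C@H](O5)[C@](C)(OB5c6ccccc6)/C=C/C(=O)CC1=C(Cl)C(=O)[C@@]2(C)OB(c3ccccc3)O[C@H]2C1=CO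
F7 | step 3 | 1-chloro-5-(dimethoxymethyl)-2-(methoxymethoxy)-3-methylbenzene | COCOc1c(C)cc(C(OC)OC)cc1Cl
F8 | step 3 | [2-chloro-6-(dimethoxymethyl)-3-(methoxymethoxy)-4-methylphenyl]magnesium chloride | COCOc1c(C)cc(C(OC)OC)c([Mg]Cl)c1Cl
F9 | step 3 | [2-chloro-6-(dimethoxymethyl)-3-(methoxymethoxy)-4-methylphenyl]methanol | COCOc1c(C)cc(C(OC)OC)c(CO)c1Cl
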